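**Plan**

1. Ring numbering used throughout: C1 = quaternary carbinol carbon (bears CH2OBz), C2 and C3 = acetoxy carbons, C4=C5 = olefin, C6 = secondary carbinol carbon. The olefin C4=C5 flanked by the two oxygen-bearing carbons C3 and C6 (a cyclohex-2-ene-1,4-diol unit) is the retron of a 7-oxabicyclo[2.2.1]heptadiene. The retrosynthesis therefore cuts C3–C4 and C5–C6, giving a 3-substituted furan (C6, C1, C2, C3 and the ring oxygen) and an acetylene equivalent.
2. Forward: a silyl-protected furan-3-ylmethanol and (Z)-1,2-bis(phenylsulfonyl)ethene give the carbocycle and the oxygen bridge in one cycloaddition. Exo dihydroxylation of the furan-derived C1=C2 olefin follows, then reductive loss of both sulfonyl groups unveils C4=C5.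
3. A lipase resolves the diol and installs the C2 acetate. Acid-catalysed acetolysis then opens the bridge at C3 with inversion, giving C3–OAc and free C6–OH. Silyl-to-benzoate exchange at the primary oxygen ends the route.
4. Stereochemistry: the bridge oxygen marks one ring face at C3 and C6. OsO4 adds on that same (exo) face, so C1–OH and C2–O are cis to C6–O. Inversion at C3 makes C3–OAc trans to C2–OAc. The absolute configuration comes from the enzyme.
5. Helpers and their removal: sulfonyl groups (activation, step 4), oxygen bridge (temporary ring, step 6), TBDPS ether (non-participating mask, step 7).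

Key step: step 2

Remark: compounds 4, 5 and 6 are racemates; their SMILES show the enantiomer that leads to the target. Step 5 gives 7 as a single enantiomer and leaves the mirror-image diol, which is removed by chromatography.

**Route**

Step 1
Reactants: 1 furan-3-ylmethanol
Product: 2 tert-butyl(furan-3-ylmethoxy)diphenylsilane
Conditions: TBDPSCl, imidazole, DMF, 0 °C to rt
Reagents that add atoms: tert-butyl(chloro)diphenylsilane, CC(C)(C)[Si](Cl)(c1ccccc1)c1ccccc1
Why: Imidazole-promoted silylation of a primary alcohol (silyl ether formation); the silyl ether is used instead of the benzoate of the target because an ester on this carbon could open the oxygen bridge from the wrong end in step 6 by neighbouring-group attack at C6.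

Step 2
Reactants: 2 tert-butyl(furan-3-ylmethoxy)diphenylsilane; 3 (Z)-1,2-bis(phenylsulfonyl)ethene
Product: 4 rac-tert-butyl{[5-endo,6-endo-bis(phenylsulfonyl)-7-oxabicyclo[2.2.1]hept-2-en-2-yl]methoxy}diphenylsilane
Conditions: CH2Cl2, 25 °C, several days, dark (2 in excess)
Reagents that add atoms: none
Why: A concerted suprafacial [4+2] cycloaddition between the furan (its two alpha carbons become C6 and C3) and the electron-poor cis-disulfonyl alkene, which stands in for acetylene, should form both bonds to the future olefin carbons C5 and C4 at once; the closest known reaction type is the Diels–Alder addition of (Z)-1,2-bis(phenylsulfonyl)ethene to furan and cyclopentadiene followed by reductive desulfonylation (acetylene-equivalent method). The cyclohexene ring is closed by intermolecular cycloaddition, and the oxygen bridge that arises with it is a temporary ring holding the C3–O and C6–O bonds cis on one face. The two bridgehead stereocenters are fixed relative to each other by addition across one furan face; the two sulfonyl-bearing centers are cis from the Z alkene (endo by the Alder rule) and disappear in step 4, so an exo isomer would converge. No regiochemical question arises because the dienophile is symmetric, and the furan is the only diene present; the adduct forms as a racemate that is resolved in step 5. The sulfonyl groups supply the activation that acetylene lacks, and the mixture is kept near room temperature because furan adducts revert on heating.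

Step 3
Reactants: 4 the bis-sulfone adduct
Product: 5 rac-2-({[tert-butyl(diphenyl)silyl]oxy}methyl)-5-endo,6-endo-bis(phenylsulfonyl)-7-oxabicyclo[2.2.1]heptane-2-exo,3-exo-diol
Conditions: OsO4 (2 mol %), NMO, acetone/H2O, rt
Reagents that add atoms: osmium tetroxide (catalytic), O=[Os](=O)(=O)=O; N-methylmorpholine N-oxide, C[N+]1([O-])CCOCC1; water, O
Why: Upjohn syn-dihydroxylation of the only C=C in 4; OsO4 should add from the exo face (the side of the oxygen bridge), as is general for 7-oxanorbornenes, which places C1–OH and C2–OH cis to each other and cis to both bridge C–O bonds.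

Step 4
Reactants: 5 the exo,exo-diol bis-sulfone
Product: 6 rac-(1S,2R,3R,4R)-2-({[tert-butyl(diphenyl)silyl]oxy}methyl)-7-oxabicyclo[2.2.1]hept-5-ene-2,3-diol (both hydroxyls exo)
Conditions: Na(Hg) (6% Na), Na2HPO4, MeOH/THF, −20 °C
Reagents that add atoms: none
Why: Reductive elimination of a vicinal bis-sulfone with sodium amalgam (the unmasking step of the acetylene-equivalent method) should create the C4=C5 double bond without touching the silyl ether or any stereocenter, since sulfinate is a far better leaving group than the bridge alkoxide.

Step 5
Reactants: 6 the racemic ene-diol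
Product: 7 (1R,2R,3S,4S)-3-({[tert-butyl(diphenyl)silyl]oxy}methyl)-3-hydroxy-7-oxabicyclo[2.2.1]hept-5-en-2-yl acetate (exo acetate on C2, exo tertiary hydroxyl on C1)
Conditions: lipase from Burkholderia cepacia (immobilised), vinyl acetate, MTBE, 30 °C, stopped near half conversion; chromatography
Reagents that add atoms: vinyl acetate, CC(=O)OC=C
Why: Lipase-catalysed irreversible transesterification (kinetic resolution of a secondary alcohol by a serine hydrolase): only the secondary exo hydroxyl can be acylated, and Kazlauskas' rule (large group = the quaternary carbon with the silyloxymethyl group, medium group = the bridgehead CH) predicts that the enantiomer drawn reacts faster, so the step should set the absolute configuration and install the C2 acetate of the target together.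

Step 6
Reactants: 7 the enantiopure monoacetate
Product: 8 (1S,2R,3S,4S)-3-({[tert-butyl(diphenyl)silyl]oxy}methyl)-3,4-dihydroxycyclohex-5-ene-1,2-diyl diacetate
Conditions: dry AcOH, TfOH (5 mol %), CH2Cl2, 4 Å molecular sieves, −20 to 0 °C; then aq. NaHCO3
Reagents that add atoms: acetic acid, CC(=O)O
Why: Acid-catalysed acetolysis of the strained allylic 1,4-anhydro bridge of a 7-oxanorbornene: acetic acid should attack the protonated ether at C3 (the bridgehead not flanked by the quaternary carbon and its endo silyloxymethyl group) from the face opposite the leaving oxygen, so C3 is inverted (C3–OAc trans to C2–OAc) while the bridge oxygen stays on C6 as the free hydroxyl cis to C1–OH; should C3 ionise instead, the exo C2 acetate is expected to cap the cation on the bridge face and acetic acid to reopen that ring at the allylic carbon with inversion (Prévost-type relay), giving the same trans-diacetate.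

Step 7
Reactants: 8 the silyl ether diacetate
Product: 9 (1S,2R,3S,4S)-3,4-dihydroxy-3-(hydroxymethyl)cyclohex-5-ene-1,2-diyl diacetate
Conditions: HF·pyridine, pyridine/THF, 0 °C to rt
Reagents that add atoms: none
Why: Fluoride cleavage of the silyl ether under buffered acidic conditions should remove the helper group without the base-induced acetyl migration that tetrabutylammonium fluoride could cause; no stereocenter is affected.

Step 8
Reactants: 9 the triol diacetate
Product: 10 [(1S,2S,5S,6R)-5,6-bis(acetyloxy)-1,2-dihydroxycyclohex-3-en-1-yl]methyl benzoate (target)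
Conditions: BzCl (1.05 equiv), 2,4,6-collidine, CH2Cl2, −40 to −20 °C
Reagents that add atoms: benzoyl chloride, O=C(Cl)c1ccccc1
Why: Sterically controlled O-acylation: the primary hydroxyl should react with benzoyl chloride much faster than the secondary allylic C6–OH next to the quaternary carbon or the tertiary C1–OH, so one equivalent at low temperature with a hindered pyridine base should give only the primary benzoate.

**Compound list**

1 | furan-3-ylmethanol | OCc1ccoc1 | starting material
2 | tert-butyl(furan-3-ylmethoxy)diphenylsilane | CC(C)(C)[Si](OCc1ccoc1)(c1ccccc1)c1ccccc1 | intermediate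
3 | (Z)-1,2-bis(phenylsulfonyl)ethene | O=S(=O)(/C=C\S(=O)(=O)c1ccccc1)c1ccccc1 | starting material
4 | rac-tert-butyl{[5-endo,6-endo-bis(phenylsulfonyl)-7-oxabicyclo[2.2.1]hept-2-en-2-yl]methoxy}diphenylsilane | O1[C@@H]2[C@@H](S(=O)(=O)c3ccccc3)[C@@H](S(=O)(=O)c3ccccc3)[C@H]1C(CO[Si](c3ccccc3)(c3ccccc3)C(C)(C)C)=C2 | intermediate
5 | rac-2-({[tert-butyl(diphenyl)silyl]oxy}methyl)-5-endo,6-endo-bis(phenylsulfonyl)-7-oxabicyclo[2.2.1]heptane-2-exo,3-exo-diol | O1[C@@H]2[C@@H](S(=O)(=O)c3ccccc3)[C@@H](S(=O)(=O)c3ccccc3)[C@H]1[C@@](O)(CO[Si](c3ccccc3)(c3ccccc3)C(C)(C)C)[C@@H]2O | intermediate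
6 | rac-(1S,2R,3R,4R)-2-({[tert-butyl(diphenyl)silyl]oxy}methyl)-7-oxabicyclo[2.2.1]hept-5-ene-2,3-diol (exo,exo) | O1[C@@H]2C=C[C@H]1[C@@](O)(CO[Si](c3ccccc3)(c3ccccc3)C(C)(C)C)[C@@H]2O | intermediate
7 | (1R,2R,3S,4S)-3-({[tert-butyl(diphenyl)silyl]oxy}methyl)-3-hydroxy-7-oxabicyclo[2.2.1]hept-5-en-2-yl acetate | O1[C@@H]2C=C[C@H]1[C@@](O)(CO[Si](c3ccccc3)(c3ccccc3)C(C)(C)C)[C@@H]2OC(C)=O | intermediate
8 | (1S,2R,3S,4S)-3-({[tert-butyl(diphenyl)silyl]oxy}methyl)-3,4-dihydroxycyclohex-5-ene-1,2-diyl diacetate | CC(=O)O[C@H]1C=C[C@H](O)[C@@](O)(CO[Si](c2ccccc2)(c2ccccc2)C(C)(C)C)[C@@H]1OC(C)=O | intermediate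
9 | (1S,2R,3S,4S)-3,4-dihydroxy-3-(hydroxymethyl)cyclohex-5-ene-1,2-diyl diacetate | CC(=O)O[C@H]1C=C[C@H](O)[C@@](O)(CO)[C@@H]1OC(C)=O | intermediate
10 | [(1S,2S,5S,6R)-5,6-bis(acetyloxy)-1,2-dihydroxycyclohex-3-en-1-yl]methyl benzoate | CC(=O)O[C@H]1C=C[C@H](O)[C@@](O)(COC(=O)c2ccccc2)[C@@H]1OC(C)=O | target

**Step count and risks**

Total steps: 8. Longest linear sequence: 8 (from furan-3-ylmethanol).

Step 6 (bridge acetolysis). What may go wrong: loss of regiocontrol in the ether cleavage (attack at the olefinic terminus with allylic shift, or ionisation at the hindered bridgehead C6), capture of an allyl cation on the wrong face if traces of water hydrolyse the acetate relay, or acid-induced loss of the silyl ether. The fallback sets out from 7 and comes back at 8. The bridge would be cleaved with the stronger nucleophile bromide (anhydrous HBr, 1.1 equiv, CH2Cl2, −30 °C), which should attack the less hindered allylic bridgehead with inversion to give (1S,2S,3S,6S)-6-bromo-2-({[tert-butyl(diphenyl)silyl]oxy}methyl)-2,3-dihydroxycyclohex-4-en-1-yl acetate F1 (bromide trans to the C2 acetate and to C6–OH). Treatment of F1 with AgOAc in dry AcOH at rt would then replace bromide by acetate with net retention. This is the classical substitution of a trans-2-acetoxy halide with anchimeric assistance: the C2 acetate displaces bromide from the opposite face, and acetate reopens the ring at the allylic carbon. Any regio- or stereoisomeric allylic bromide should be funnelled through the same C2-capped ion, so 8 results.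

Step 5 (lipase resolution). What may go wrong: poor enantiomer discrimination or no turnover at a carbinol next to a quaternary carbon, or the opposite enantiomer preference. The fallback sets out from 6 and comes back at 7. Racemic 6 would be esterified at the secondary hydroxyl with (1S,4R)-camphanoyl chloride (pyridine, cat. DMAP, CH2Cl2). This gives the (1S,4R)-camphanate of the (1S,2R,3R,4R) diol F2 and the (1S,4R)-camphanate of the mirror-image diol F3, two diastereomers to be separated by crystallisation or chromatography. Methanolysis of F2 (K2CO3, MeOH, 0 °C) returns 6 as the single enantiomer whose SMILES stands in the list. Ac2O/pyridine at 0 °C then acetylates only the secondary hydroxyl, giving 7.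

Step 8 (selective benzoylation). What may go wrong: over-acylation at C6–OH, or base-induced acetyl migration from C2–O to the primary oxygen before the benzoate is in place. The fallback sets out from 9 and comes back at 10. The benzoate would be introduced by enzymatic transesterification with vinyl benzoate (Candida antarctica lipase B, MTBE, 30 °C), which is neutral and selective for primary hydroxyls. This fallback makes no new compound (F0).

**Further compounds**

F1 | step 6 | (1S,2S,3S,6S)-6-bromo-2-({[tert-butyl(diphenyl)silyl]oxy}methyl)-2,3-dihydroxycyclohex-4-en-1-yl acetate | Br[C@H]1C=C[C@H](O)[C@@](O)(CO[Si](c2ccccc2)(c2ccccc2)C(C)(C)C)[C@@H]1OC(C)=O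
F2 | step 5 | (1S,4R)-camphanate of the (1S,2R,3R,4R) enantiomer of 6 at the secondary exo hydroxyl | O1[C@@H]2C=C[C@H]1[C@@](O)(CO[Si](c3ccccc3)(c3ccccc3)C(C)(C)C)[C@@H]2OC(=O)[C@@]12CC[C@@](C)(C(=O)O1)C2(C)C
F3 | step 5 | (1S,4R)-camphanate of the mirror-image (1R,2S,3S,4S) diol (diastereomer removed) | O1[C@H]2C=C[C@@H]1[C@](O)(CO[Si](c3ccccc3)(c3ccccc3)C(C)(C)C)[C@H]2OC(=O)[C@@]12CC[C@@](C)(C(=O)O1)C2(C)C
F0 | step 8 | none | none
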